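## Retrosynthetic overview

1. The C2–C3 bond is cut first. This gives anomeric acetate 25 and the propanoate silyl ketene acetal 28. A catalyst-controlled peroxycarbenium alkylation sets C3 and C2.
2. The 1,2-dioxane (O1–O2–C3–C4–C5–C6) is traced back to the four-membered carbocycle of cyclobutanol 22. O2 is inserted into its C3–C6 bond, so four ring atoms become six.
3. Enabling feature: the ring carbons C3–C6 are contiguous, C6 is fully substituted (CH3, CH2CH2–decalin), and C3 is at the acetal oxidation level. The cyclobutyloxy radical therefore opens only towards the tertiary C6 radical, and the new OOH closes back on the C3 aldehyde.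
4. The cyclobutanol comes from methyl ketone 17 by sulfonium cyclopropylide spiroannulation. The exocyclic CH2 comes from cis-octalone 15.
5. Ring order: ring A (2-methylcyclohexenone, asymmetric conjugate methylation, Michael quaternisation), then ring B (Negishi coupling, vinyl addition, ring-closing metathesis), then the cyclobutane, then the 1,2-dioxane.

Key step: step 14

Abbreviation: Dec = (2R,3S,4aR,8aS)-2,3,6-trimethyl-1-methylidene-1,2,3,4,4a,7,8,8a-octahydronaphthalen-2-yl (cis-fused). The dioxane locants O1, O2 and C3–C6 are used as in line 2 above. C2 is the propanoate α-carbon.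

Assumption: the sense of induction of the phosphoramidite in step 1 and of the chiral acid in step 17 is taken as drawn; the mirror-image ligand or acid would be used if the opposite sense is found.

## Route

Step 1
Reactants: 1 2-methylcyclohex-2-en-1-one
Product: 3 (S)-[(2,3-dimethylcyclohex-1-en-1-yl)oxy]trimethylsilane, via methylzinc enolate 2 (not isolated)
Conditions: Me2Zn, Cu(OTf)2 (2 mol %), (S,R,R)-O,O'-(1,1'-binaphthyl-2,2'-diyl) N,N-bis(1-phenylethyl)phosphoramidite (4 mol %), toluene, −30 °C; then TMSOTf, −30 → 0 °C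
Reagents that add atoms: dimethylzinc C[Zn]C; trimethylsilyl trifluoromethanesulfonate C[Si](C)(C)OS(=O)(=O)C(F)(F)F
Why: Copper-catalysed asymmetric conjugate addition, in which the chiral copper–phosphoramidite complex delivers methyl to one enone face and should set C3 as S, while silylation of 2 fixes the tetrasubstituted enol ether.

Step 2
Reactants: 3 (S)-[(2,3-dimethylcyclohex-1-en-1-yl)oxy]trimethylsilane; 4 but-3-en-2-one
Product: 5 (2R,3S)-2,3-dimethyl-2-(3-oxobutyl)cyclohexan-1-one
Conditions: BF3·OEt2, i-PrOH, CH2Cl2, −78 °C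
Reagents that add atoms: none
Why: Mukaiyama–Michael addition, in which BF3-activated 4 is attacked by the enol ether on the face anti to the pseudoaxial C3 methyl group, which should set the quaternary C2 as R (methyl groups cis, oxobutyl chain trans to the C3 methyl).

Step 3
Reactants: 5 (2R,3S)-2,3-dimethyl-2-(3-oxobutyl)cyclohexan-1-one
Product: 6 (2R,3S)-2,3-dimethyl-2-[2-(2-methyl-1,3-dioxolan-2-yl)ethyl]cyclohexan-1-one
Conditions: TMSOCH2CH2OTMS, TMSOTf (cat.), CH2Cl2, −78 °C
Reagents that add atoms: 1,2-bis(trimethylsilyloxy)ethane C[Si](C)(C)OCCO[Si](C)(C)C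
Why: Kinetic ketalisation with the bis-silyl glycol ether should take only the unhindered methyl ketone, because the ring ketone is flanked by the quaternary carbon, and no stereocentre is affected.

Step 4
Reactants: 6 (2R,3S)-2,3-dimethyl-2-[2-(2-methyl-1,3-dioxolan-2-yl)ethyl]cyclohexan-1-one
Product: 8 (5S,6R)-5,6-dimethyl-6-[2-(2-methyl-1,3-dioxolan-2-yl)ethyl]cyclohex-2-en-1-one, via lithium enolate 7 (not isolated)
Conditions: LDA, THF, −78 °C; then N-tert-butylbenzenesulfinimidoyl chloride, −78 °C
Reagents that add atoms: none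
Why: One-pot dehydrogenation of a ketone enolate with a sulfinimidoyl chloride, in which only one α-carbon carries hydrogen and S-attack on 7 followed by intramolecular syn elimination should give the enone without touching the two stereocentres.

Step 5
Reactants: 8 (5S,6R)-5,6-dimethyl-6-[2-(2-methyl-1,3-dioxolan-2-yl)ethyl]cyclohex-2-en-1-one
Product: 9 (5S,6R)-2-iodo-5,6-dimethyl-6-[2-(2-methyl-1,3-dioxolan-2-yl)ethyl]cyclohex-2-en-1-one
Conditions: I2, pyridine, CH2Cl2, 0 °C → rt
Reagents that add atoms: iodine II
Why: α-Iodination of an enone by the addition–elimination (Baylis–Hillman-type) pathway, in which pyridine adds at the β-carbon, the enolate is iodinated and pyridine leaves again.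

Step 6
Reactants: 9 (5S,6R)-2-iodo-5,6-dimethyl-6-[2-(2-methyl-1,3-dioxolan-2-yl)ethyl]cyclohex-2-en-1-one; 10 4-bromo-2-methylbut-1-ene
Product: 12 (5S,6R)-5,6-dimethyl-2-(3-methylbut-3-en-1-yl)-6-[2-(2-methyl-1,3-dioxolan-2-yl)ethyl]cyclohex-2-en-1-one, via homomethallylzinc bromide 11 (not isolated)
Conditions: 10, Zn dust, LiCl, THF, 40 °C; then 9, PdCl2(dppf) (5 mol %), THF, rt → 50 °C
Reagents that add atoms: none
Why: Negishi cross-coupling of an α-iodoenone with a primary alkylzinc halide (oxidative addition of zerovalent palladium, transmetalation, reductive elimination), the wide-bite-angle ligand holding back β-hydride elimination.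

Step 7
Reactants: 12 (5S,6R)-5,6-dimethyl-2-(3-methylbut-3-en-1-yl)-6-[2-(2-methyl-1,3-dioxolan-2-yl)ethyl]cyclohex-2-en-1-one
Product: 14 (2R,3S,5R,6S)-5-ethenyl-2,3-dimethyl-6-(3-methylbut-3-en-1-yl)-2-[2-(2-methyl-1,3-dioxolan-2-yl)ethyl]cyclohexan-1-one, via bromomagnesium enolate 13 (not isolated)
Conditions: CH2=CHMgBr, CuI·2LiCl (10 mol %), THF, −78 → −40 °C; then AcOH in THF, −78 °C
Reagents that add atoms: vinylmagnesium bromide C=C[Mg]Br
Why: Copper-catalysed conjugate addition followed by kinetic protonation, in which vinyl adds axially and trans to the ring methyl two carbons away (sets C5 as R), and 13 is protonated axially on the face opposite the axial vinyl group (sets C6 as S, the two alkenyl chains cis).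

Step 8
Reactants: 14 (2R,3S,5R,6S)-5-ethenyl-2,3-dimethyl-6-(3-methylbut-3-en-1-yl)-2-[2-(2-methyl-1,3-dioxolan-2-yl)ethyl]cyclohexan-1-one
Product: 15 (2R,3S,4aR,8aS)-2,3,6-trimethyl-2-[2-(2-methyl-1,3-dioxolan-2-yl)ethyl]-3,4,4a,7,8,8a-hexahydronaphthalen-1(2H)-one
Conditions: second-generation Grubbs catalyst (5 mol %), CH2Cl2, 40 °C
Reagents that add atoms: none
Why: Ring-closing metathesis of the vinyl and isopropenyl-type termini closes ring B as the trisubstituted cyclohexene, and the neutral conditions leave the epimerisable C8a untouched.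

Step 9
Reactants: 15 (2R,3S,4aR,8aS)-2,3,6-trimethyl-2-[2-(2-methyl-1,3-dioxolan-2-yl)ethyl]-3,4,4a,7,8,8a-hexahydronaphthalen-1(2H)-one
Product: 16 2-methyl-2-[2-(Dec)ethyl]-1,3-dioxolane
Conditions: Cp2TiMe2, toluene, 75 °C, dark
Reagents that add atoms: dimethyltitanocene [CH3-].[CH3-].[Ti+4].[cH-]1cccc1.[cH-]1cccc1
Why: Petasis methylenation, in which thermally formed titanocene methylidene undergoes [2+2] cycloaddition and cycloreversion with the hindered ketone and, being non-basic, should not epimerise C8a.

Step 10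
Reactants: 16 2-methyl-2-[2-(Dec)ethyl]-1,3-dioxolane
Product: 17 4-(Dec)butan-2-one
Conditions: 1 M aq HCl, THF, rt
Reagents that add atoms: water O
Why: Acid-catalysed ketal hydrolysis under mild conditions that should not isomerise the exocyclic alkene.

Step 11
Reactants: 17 4-(Dec)butan-2-one; 18 cyclopropyldiphenylsulfonium tetrafluoroborate
Product: 20 2-methyl-2-[2-(Dec)ethyl]-1-oxaspiro[2.2]pentane (both epimers at the epoxide carbon), via diphenylsulfonium cyclopropylide 19 (not isolated)
Conditions: KOH (powder), DMSO, rt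
Reagents that add atoms: none
Why: Corey–Chaykovsky-type epoxidation with a sulfonium cyclopropylide, in which addition to the methyl ketone and displacement of diphenyl sulfide give the oxaspiropentane; the new centre is not controlled, which is harmless because it becomes planar in step 14.

Step 12
Reactants: 20 2-methyl-2-[2-(Dec)ethyl]-1-oxaspiro[2.2]pentane
Product: 21 2-methyl-2-[2-(Dec)ethyl]cyclobutan-1-one (both C2 epimers)
Conditions: LiBF4 (cat.), toluene, rt
Reagents that add atoms: none
Why: Lewis acid-induced oxaspiropentane–cyclobutanone rearrangement (semipinacol type), in which opening at the tertiary C–O bond gives a cyclopropylcarbinyl cation and a strain-driven 1,2-shift of a cyclopropane bond gives the 2,2-disubstituted cyclobutanone.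

Step 13
Reactants: 21 2-methyl-2-[2-(Dec)ethyl]cyclobutan-1-one
Product: 22 2-methyl-2-[2-(Dec)ethyl]cyclobutan-1-ol (mixture of diastereomers at both ring centres)
Conditions: NaBH4, MeOH, 0 °C
Reagents that add atoms: none
Why: Borohydride reduction of the strained, electrophilic ketone; the carbinol configuration is irrelevant because this carbon becomes the aldehyde in step 14.

Step 14
Reactants: 22 2-methyl-2-[2-(Dec)ethyl]cyclobutan-1-ol
Product: 24 6-methyl-6-[2-(Dec)ethyl]-1,2-dioxan-3-ol (epimers at C6 and anomers at C3), via hydroperoxy aldehyde 23 (not isolated)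
Conditions: Co(acac)2 (10 mol %), O2 (1 atm), MeCN, rt
Reagents that add atoms: dioxygen O=O
Why: Ligand exchange of 22 on the trivalent cobalt species formed from Co(acac)2 and O2, followed by homolysis, gives the cyclobutyloxy radical, whose strain-releasing β-scission breaks the C3–C6 bond on the quaternary side to leave the C3 aldehyde and the tertiary C6 radical; triplet O2 adds to C6 and the peroxyl radical is reduced and protonated within the cobalt cycle to 23, so that O2 is inserted into the four-membered ring. The closest known reaction type is the Co(acac)2/O2 oxidative ring expansion of secondary cyclobutanols to 1,2-dioxan-3-ols. The 1,2-dioxane closes by 6-exo-trig addition of the terminal hydroperoxide oxygen to the aldehyde (hemiperacetal formation). C3 is a labile anomeric centre that is erased in step 17, and C6 comes from a planar radical remote from every stereocentre, so no element controls it: both C6 epimers are expected and are carried on to step 17, where they become separable cis/trans ring isomers. Regioselectivity of the scission is secured by the fully substituted C6 (tertiary against primary radical), and chemoselectivity by the rate of O2 capture in O2-saturated solution, which should outrun 6-endo or 5-exo attack of the C6 radical on the exocyclic methylene group. No hydride or silane is present, so the two alkenes should not be hydroperoxidised.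

Step 15
Reactants: 24 6-methyl-6-[2-(Dec)ethyl]-1,2-dioxan-3-ol
Product: 25 6-methyl-6-[2-(Dec)ethyl]-1,2-dioxan-3-yl acetate (epimers at C6 and C3)
Conditions: Ac2O, pyridine, DMAP (cat.), CH2Cl2, 0 °C
Reagents that add atoms: acetic anhydride CC(=O)OC(C)=O
Why: O-Acylation of the peroxyhemiacetal traps the closed form as the anomeric acetate, which is the leaving group for step 17; the anomeric centre is erased on ionisation.

Step 16
Reactants: 26 methyl propanoate
Product: 28 (E)-tert-butyl[(1-methoxyprop-1-en-1-yl)oxy]dimethylsilane, via lithium E-enolate 27 (not isolated)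
Conditions: LDA, THF, −78 °C; then TBSCl, DMPU, −78 °C → rt
Reagents that add atoms: tert-butyldimethylsilyl chloride CC(C)(C)[Si](C)(C)Cl
Why: Kinetic ester enolisation in THF through the cyclic deprotonation transition state gives the E-enolate 27, and O-silylation keeps this geometry.

Step 17
Reactants: 25 6-methyl-6-[2-(Dec)ethyl]-1,2-dioxan-3-yl acetate; 28 (E)-tert-butyl[(1-methoxyprop-1-en-1-yl)oxy]dimethylsilane
Product: 29 methyl (2S)-2-{(3R,6R)-6-methyl-6-[2-(Dec)ethyl]-1,2-dioxan-3-yl}propanoate
Conditions: (S,S)-imidodiphosphorimidate acid built from two (S)-3,3'-bis[3,5-bis(trifluoromethyl)phenyl]-1,1'-bi-2-naphthol units with two P=N–SO2CF3 groups (2 mol %), Et2O/pentane, −78 °C; chromatography removes the 6-epimer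
Reagents that add atoms: none
Why: Proposed new method: the chiral acid is silylated by 28 and the resulting silylium ion pair abstracts acetate from either anomer of 25, giving the six-membered peroxycarbenium ion (O2=C3) paired with the confined chiral anion, which leaves one face of C3 open to the ketene acetal; C–C bond formation through an open antiperiplanar transition state should set C3 as R by catalyst control and C2 as S (2,3-syn) through the E geometry of 28, and TBSOAc leaves as the catalyst is re-silylated. The closest known reaction types are additions of silyl ketene acetals to cyclic aliphatic oxocarbenium ions from lactol acetates under the same class of confined acids, and the achiral Lewis acid-catalysed substitution of 3-acetoxy-1,2-dioxanes by silyl ketene acetals. Because C3 is fixed by the catalyst for both C6 epimers, 29 (C3 chain cis to the C6 ethyl-decalin chain, matched with the inherent 3,6-cis preference) and its 6-epimer are ring diastereomers that can be separated.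

## Compound list

1 | 2-methylcyclohex-2-en-1-one | CC1=CCCCC1=O | starting material
2 | methylzinc (S)-2,3-dimethylcyclohex-1-en-1-olate | C[C@H]1CCCC(O[Zn]C)=C1C | intermediate
3 | (S)-[(2,3-dimethylcyclohex-1-en-1-yl)oxy]trimethylsilane | C[C@H]1CCCC(O[Si](C)(C)C)=C1C | intermediate
4 | but-3-en-2-one | C=CC(C)=O | starting material
5 | (2R,3S)-2,3-dimethyl-2-(3-oxobutyl)cyclohexan-1-one | O=C1CCC[C@H](C)[C@@]1(C)CCC(C)=O | intermediate
6 | (2R,3S)-2,3-dimethyl-2-[2-(2-methyl-1,3-dioxolan-2-yl)ethyl]cyclohexan-1-one | O=C1CCC[C@H](C)[C@@]1(C)CCC1(C)OCCO1 | intermediate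
7 | lithium enolate of 6 | [Li]OC1=CCC[C@H](C)[C@@]1(C)CCC1(C)OCCO1 | intermediate
8 | (5S,6R)-5,6-dimethyl-6-[2-(2-methyl-1,3-dioxolan-2-yl)ethyl]cyclohex-2-en-1-one | O=C1C=CC[C@H](C)[C@@]1(C)CCC1(C)OCCO1 | intermediate
9 | (5S,6R)-2-iodo-5,6-dimethyl-6-[2-(2-methyl-1,3-dioxolan-2-yl)ethyl]cyclohex-2-en-1-one | O=C1C(I)=CC[C@H](C)[C@@]1(C)CCC1(C)OCCO1 | intermediate
10 | 4-bromo-2-methylbut-1-ene | C=C(C)CCBr | starting material
11 | (3-methylbut-3-en-1-yl)zinc bromide | C=C(C)CC[Zn]Br | intermediate
12 | (5S,6R)-5,6-dimethyl-2-(3-methylbut-3-en-1-yl)-6-[2-(2-methyl-1,3-dioxolan-2-yl)ethyl]cyclohex-2-en-1-one | O=C1C(CCC(C)=C)=CC[C@H](C)[C@@]1(C)CCC1(C)OCCO1 | intermediate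
13 | bromomagnesium enolate formed by vinyl addition to 12 | Br[Mg]OC1=C(CCC(C)=C)[C@@H](C=C)C[C@H](C)[C@@]1(C)CCC1(C)OCCO1 | intermediate
14 | (2R,3S,5R,6S)-5-ethenyl-2,3-dimethyl-6-(3-methylbut-3-en-1-yl)-2-[2-(2-methyl-1,3-dioxolan-2-yl)ethyl]cyclohexan-1-one | O=C1[C@@H](CCC(C)=C)[C@@H](C=C)C[C@H](C)[C@@]1(C)CCC1(C)OCCO1 | intermediate
15 | (2R,3S,4aR,8aS)-2,3,6-trimethyl-2-[2-(2-methyl-1,3-dioxolan-2-yl)ethyl]-3,4,4a,7,8,8a-hexahydronaphthalen-1(2H)-one, cis-fused | O=C1[C@H]2CCC(C)=C[C@H]2C[C@H](C)[C@@]1(C)CCC1(C)OCCO1 | intermediate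
16 | 2-methyl-2-[2-(Dec)ethyl]-1,3-dioxolane | C=C1[C@H]2CCC(C)=C[C@H]2C[C@H](C)[C@@]1(C)CCC1(C)OCCO1 | intermediate
17 | 4-(Dec)butan-2-one | C=C1[C@H]2CCC(C)=C[C@H]2C[C@H](C)[C@@]1(C)CCC(C)=O | intermediate
18 | cyclopropyldiphenylsulfonium tetrafluoroborate | c1ccc(cc1)[S+](C1CC1)c1ccccc1.F[B-](F)(F)F | starting material
19 | diphenylsulfonium cyclopropylide | c1ccc(cc1)[S+]([C-]1CC1)c1ccccc1 | intermediate
20 | 2-methyl-2-[2-(Dec)ethyl]-1-oxaspiro[2.2]pentane, both epimers at the epoxide carbon | C=C1[C@H]2CCC(C)=C[C@H]2C[C@H](C)[C@@]1(C)CCC1(C)OC12CC2 | intermediate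
21 | 2-methyl-2-[2-(Dec)ethyl]cyclobutan-1-one, both C2 epimers | C=C1[C@H]2CCC(C)=C[C@H]2C[C@H](C)[C@@]1(C)CCC1(C)CCC1=O | intermediate
22 | 2-methyl-2-[2-(Dec)ethyl]cyclobutan-1-ol, diastereomer mixture at C1 and C2 | C=C1[C@H]2CCC(C)=C[C@H]2C[C@H](C)[C@@]1(C)CCC1(C)CCC1O | intermediate
23 | 4-hydroperoxy-4-methyl-6-(Dec)hexanal, both C4 epimers | C=C1[C@H]2CCC(C)=C[C@H]2C[C@H](C)[C@@]1(C)CCC(C)(CCC=O)OO | intermediate
24 | 6-methyl-6-[2-(Dec)ethyl]-1,2-dioxan-3-ol, epimers at C6 and C3 | C=C1[C@H]2CCC(C)=C[C@H]2C[C@H](C)[C@@]1(C)CCC1(C)CCC(O)OO1 | intermediate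
25 | 6-methyl-6-[2-(Dec)ethyl]-1,2-dioxan-3-yl acetate, epimers at C6 and C3 | C=C1[C@H]2CCC(C)=C[C@H]2C[C@H](C)[C@@]1(C)CCC1(C)CCC(OC(C)=O)OO1 | intermediate
26 | methyl propanoate | CCC(=O)OC | starting material
27 | lithium (Z)-1-methoxyprop-1-en-1-olate | C/C=C(/O[Li])OC | intermediate
28 | (E)-tert-butyl[(1-methoxyprop-1-en-1-yl)oxy]dimethylsilane | C/C=C(/O[Si](C)(C)C(C)(C)C)OC | intermediate
29 | methyl (2S)-2-{(3R,6R)-6-methyl-6-[2-(Dec)ethyl]-1,2-dioxan-3-yl}propanoate | C=C1[C@H]2CCC(C)=C[C@H]2C[C@H](C)[C@@]1(C)CC[C@]1(C)CC[C@H]([C@H](C)C(=O)OC)OO1 | target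

## Step count

Total step count: 17.
Longest linear sequence: 16 (steps 1–15 and 17).

## Steps most likely to fail

**1. Step 17.**
- What may go wrong: the chiral anion may discriminate the faces of the flat peroxycarbenium ion poorly, the 2,3-syn/anti selectivity may be low, the O–O bond may fragment heterolytically, or the 1,1-disubstituted alkene may be protonated.
- Fallback (known chemistry), from 24 to 29: the open-chain tautomer of 24 reacts with the stabilised ylide methyl 2-(triphenylphosphoranylidene)propanoate (CH2Cl2, rt) in a Wittig olefination. This gives the methyl (E)-6-hydroperoxy-2,6-dimethyl-8-(Dec)oct-2-enoate F1.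
- Et2NH in CF3CH2OH then triggers the 6-exo-trig oxa-Michael ring closure. Net anti addition of O and H across the E-alkene should give the 2,3-syn relationship, and 29 is separated from its ring isomers.

**2. Step 14.**
- What may go wrong: O2 capture at the planar C6 radical has no facial selectivity, so part of the material ends as the 6-epimer. Peroxyl radicals may also cause allylic autoxidation of ring B.
- Fallback, from 17 to 24 as the single 6R epimer, keeping a ring enlargement from five to six atoms:
  - Catalytic asymmetric Corey–Chaykovsky reaction with excess dimethyloxosulfonium methylide, LaLi3(binaphthoxide)3 (the enantiomer that gives the S epoxide), tris(2,4,6-trimethoxyphenyl)phosphine oxide and molecular sieves in THF. This gives the (2S)-2-methyl-2-[2-(Dec)ethyl]oxirane F2 and, in the same pot, the (2S)-2-methyl-2-[2-(Dec)ethyl]oxetane F3.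
  - Ethereal H2O2 with catalytic TMSOTf opens the oxetane at the tertiary carbon with inversion, giving the (3R)-3-hydroperoxy-3-methyl-5-(Dec)pentan-1-ol F4.
  - TEMPO/PhI(OAc)2 oxidation gives the (5R)-5-methyl-5-[2-(Dec)ethyl]-1,2-dioxolan-3-ol F5.
  - Excess Ph3P=CHOMe opens the five-membered ring, giving the (4R)-4-hydroperoxy-1-methoxy-4-methyl-6-(Dec)hex-1-ene F6.
  - Dilute aqueous acid closes F6 to 24.

**3. Step 7.**
- What may go wrong: the cis relationship may be lost through enolate equilibration or epimerisation at the carbon next to the ketone, or 1,2-addition may compete.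
- Fallback, from 8 to 15:
  - A thermal or high-pressure Diels–Alder reaction of 8 with 2-(trimethylsilyloxy)buta-1,3-diene adds suprafacially, anti to the ring methyl group, and gives the cis-fused silyl enol ether adduct F7.
  - Mild acid gives the cis-fused 1,6-dione F8.
  - KHMDS and N-(5-chloropyridin-2-yl)bis(trifluoromethanesulfonimide) enolise the unhindered ketone towards the ring-fusion side, as cis-fused 2-decalones do. This gives the enol triflate F9.
  - MeZnCl with Pd(PPh3)4 installs the vinylic methyl group and gives 15.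

## Further compounds

F1 | step 17 | methyl (E)-6-hydroperoxy-2,6-dimethyl-8-(Dec)oct-2-enoate | C=C1[C@H]2CCC(C)=C[C@H]2C[C@H](C)[C@@]1(C)CCC(C)(CC/C=C(\C)C(=O)OC)OO
F2 | step 14 | (2S)-2-methyl-2-[2-(Dec)ethyl]oxirane | C=C1[C@H]2CCC(C)=C[C@H]2C[C@H](C)[C@@]1(C)CC[C@@]1(C)CO1
F3 | step 14 | (2S)-2-methyl-2-[2-(Dec)ethyl]oxetane | C=C1[C@H]2CCC(C)=C[C@H]2C[C@H](C)[C@@]1(C)CC[C@@]1(C)CCO1
F4 | step 14 | (3R)-3-hydroperoxy-3-methyl-5-(Dec)pentan-1-ol | C=C1[C@H]2CCC(C)=C[C@H]2C[C@H](C)[C@@]1(C)CC[C@](C)(CCO)OO
F5 | step 14 | (5R)-5-methyl-5-[2-(Dec)ethyl]-1,2-dioxolan-3-ol | C=C1[C@H]2CCC(C)=C[C@H]2C[C@H](C)[C@@]1(C)CC[C@]1(C)CC(O)OO1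
F6 | step 14 | (4R)-4-hydroperoxy-1-methoxy-4-methyl-6-(Dec)hex-1-ene | C=C1[C@H]2CCC(C)=C[C@H]2C[C@H](C)[C@@]1(C)CC[C@](C)(CC=COC)OO
F7 | step 7 | cis-fused Diels–Alder adduct of 8, 6-(trimethylsilyloxy)-3,4,4a,5,8,8a-hexahydronaphthalen-1(2H)-one with the substituents and configuration of 15 | O=C1[C@H]2CC=C(O[Si](C)(C)C)C[C@H]2C[C@H](C)[C@@]1(C)CCC1(C)OCCO1
F8 | step 7 | cis-fused octahydronaphthalene-1,6-dione with the substituents and configuration of 15 | O=C1[C@H]2CCC(=O)C[C@H]2C[C@H](C)[C@@]1(C)CCC1(C)OCCO1
F9 | step 7 | cis-fused enol triflate, 15 with OSO2CF3 in place of the vinylic methyl group | O=C1[C@H]2CCC(OS(=O)(=O)C(F)(F)F)=C[C@H]2C[C@H](C)[C@@]1(C)CCC1(C)OCCO1
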